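Time first: the east run reads Q at 16.9 % after 0.333 h and 17.8 % after 2.50 h, a gain of 0.9 percentage points against a scatter of 1 point, so we leave the 2.0 h of the new flask as it is and ask what its charge is worth.

| flask | J | X | D | remark | time |
|---|---|---|---|---|---|
| east | 1 M | 0.050 M | 15 mM | run made earlier |  |
| south | 1 M | 0.075 M | 15 mM | run made earlier |  |
| south-east | 1 M | 0.10 M | 7.5 mM | run made earlier |  |
| flask | 1.0 M | 0.100 M | 15 mM |  | 2.0 h |

| run | time / h | Q / % | J / % |
|---|---|---|---|
| east | 0.333 | 16.9 | 82.0 |
| east | 0.667 | 18.3 | 82.8 |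
| east | 1.00 | 20.2 | 81.3 |
| east | 1.33 | 17.9 | 84.5 |
| east | 1.50 | 17.6 | 82.8 |
| east | 2.00 | 17.5 | 82.9 |
| east | 2.50 | 17.8 | 82.3 |
| south | 0.200 | 13.4 | 88.1 |
| south | 0.333 | 12.3 | 87.8 |
| south | 0.417 | 11.8 | 89.4 |
| south | 0.667 | 11.5 | 88.9 |
| south | 1.00 | 11.1 | 86.7 |
| south | 1.50 | 10.6 | 87.9 |
| south | 2.50 | 13.4 | 88.5 |
| south-east | 0.200 | 4.1 | 96.1 |
| south-east | 0.667 | 4.2 | 95.0 |
| south-east | 1.00 | 2.3 | 95.8 |
| south-east | 1.50 | 4.8 | 94.8 |
| south-east | 2.50 | 5.4 | 96.4 |

(readings scatter by 1 percentage point)

- the average divides the monomer in chains by the number of chains begun, living and dead together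
- the numbers in the tables scatter by 1 percentage point (one standard deviation)
- candidate steps: J + D -> E; J + L -> Q + L; L + X -> Z; J + D -> L + Q
- the earlier runs do not show the number of chains; that part of a forecast is a guess

* average number of monomer units in a chain (chains begun, living or dead) at 2.0 h
* part of the J that has reacted at 2.0 h

1. The seven east readings of Q average 18.0 %, with D at 0.300 of X. That gives 0.663: the stop number, the natural log of one over the fraction of J left, divided by D as a fraction of X.
2. The south readings average 12.0 %, with D at 0.200 of X, and read 0.640. Between these two runs the number barely moves, so we freeze it at the east value.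
3. The new flask has D at 0.150 of X, so we reckon 9.46 % of its J reacted.
4. If each D begins one chain, which is our guess because the runs do not show chains, dp is that fraction times J over D, 6.31.
5. We decide to charge the flask as written and take one sample at the end.
6. The forecast differs from us, with 8.9 % and a dp of 8; of the chains it says: “The runs cannot show this split”.

    J + D → E (k = 2.11 × 10⁻⁴ M⁻¹ s⁻¹)
    J + L → Q + L, rate k2*[L]*[J] (k = 0.0339 M⁻¹ s⁻¹)
    L + X → Z (k = 0.0657 M⁻¹ s⁻¹)
    J + D → L + Q (k = 0.0266 M⁻¹ s⁻¹)

The flask gives 9.37 % reacted and a dp of 6.29, with E at 0.0118 % of the J charged; the forecast's dp is 1.27 times that. The neighbouring flask has the same charge except J at 0.60 M. J is not in the ratio, so the frozen stop number again gives 9.46 %, and one chain per D gives a dp of 3.78. That neighbouring flask reacts 10.3 % of its J, with a dp of 4.15, higher than our reckoning, and D, the limiting reagent, stands at 0 % of its charge after 2.00 h.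

All runs were computed from invented constants, and the scatter is random.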